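A direct plan would buy rings A and C and build only ring B: bromoalkyne A1, trimmed from a terpene aldehyde, would be lithiated and acylated with ester A2 to ynone A3; a sulfonium methylide and cationic gold would close ring B at its C–O bonds to bromide A4, whose zinc reagent would be coupled with bromofuraldehyde A5 to aldehyde A6 before a Doebner condensation. Weakest would be the one-flask ylide/gold furan annulation (unprecedented; the ylide can alkylate the bromide, sulfide and halide poison gold), the ester acylation of a bromide-bearing acetylide (over-addition), and the four functional-group steps that only make A1 (length without complexity).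

Rings B and C are both 2,4-disubstituted furans, and each is cut across its C3=C4 bond into a secondary vinyl carbinol (O1, C2, C3 and the C2 substituent) and a 2-alkylacrolein (C4, C5 and the C4 substituent). Cross-metathesis joins the two chains at exactly this ring bond and acid cyclodehydrates the γ-hydroxyenal, so a single operation couples two fragments, builds the furan and fixes the 2,4-pattern by connectivity; for ring C it also carries the (E)-enoate in. No ynone, ylide annulation, halide-bearing acetylide or terpene trimming is left: carbinols come from aldehydes and vinylmagnesium bromide, enals from aldehydes and formaldehyde, the stereocentre from catalysis.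

Key step: step 10

Remark: the copper–diphosphine catalyst of step 1 is assumed to give the (3S)-ester with the ligand enantiomer named; if the sense of induction is the opposite, the mirror-image ligand would be used and nothing else changes.

**Step 1**
Reactants: 1 2-(4-bromobutyl)-1,3-dioxolane; 2 methyl (2E)-but-2-enoate
Product: 4 methyl (3S)-7-(1,3-dioxolan-2-yl)-3-methylheptanoate, via Grignard reagent 3 (not isolated)
Conditions: 1, Mg, Et2O, 35 °C; then 2, CuBr·SMe2 (5 mol%), (R)-1-[(S)-2-(diphenylphosphanyl)ferrocenyl]ethyldicyclohexylphosphane (6 mol%), t-BuOMe, −75 °C; aq NH4Cl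
Reagents that add atoms: none
Why: Copper-catalysed asymmetric conjugate addition of a Grignard reagent to an α,β-unsaturated ester: the chiral ferrocenyl diphosphine–copper complex selects one face of the crotonate and so sets the (S) methyl-bearing centre, the dioxolane being inert to the Grignard reagent at −75 °C.

**Step 2**
Reactants: 4 methyl (3S)-7-(1,3-dioxolan-2-yl)-3-methylheptanoate
Product: 6 (3RS,5S)-9-(1,3-dioxolan-2-yl)-5-methylnon-1-en-3-ol, via aldehyde 5 (not isolated)
Conditions: i-Bu2AlH (1.1 equiv), CH2Cl2, −78 °C; then CH2=CHMgBr (3 equiv), THF, −78 → 0 °C; aq NH4Cl, aq potassium sodium tartrate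
Reagents that add atoms: vinylmagnesium bromide, C=C[Mg]Br
Why: One-pot partial reduction/Grignard addition: the aluminium hemiacetal of the ester is stable at −78 °C and releases aldehyde 5 only as the vinyl Grignard reagent traps it; the new carbinol centre is formed without control and is of no consequence because it becomes C2 of ring B, while the (S) centre, β to the carbonyl, cannot epimerise.

**Step 3**
Reactants: 7 3-bromofuran; 1 2-(4-bromobutyl)-1,3-dioxolane
Product: 10 5-(furan-3-yl)pentanal, via alkylzinc bromide 8 (not isolated), via dioxolane 9 (not isolated)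
Conditions: 1, Zn dust (activated with BrCH2CH2Br and Me3SiCl), LiCl, THF, 50 °C; then 7, Pd(OAc)2 (2 mol%), SPhos (4 mol%), THF, 25 °C; then 2 M HCl, 25 °C
Reagents that add atoms: water, O
Why: Negishi cross-coupling: LiCl-assisted zinc insertion into the primary C–Br bond leaves the dioxolane untouched, zerovalent palladium with the bulky biarylphosphine couples the alkylzinc bromide at C3 of the bromofuran faster than β-hydride elimination, and dilute acid then hydrolyses the dioxolane at room temperature, which a 3-alkylfuran should tolerate.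

**Step 4**
Reactants: 10 5-(furan-3-yl)pentanal
Product: 12 5-(furan-3-yl)-2-methylidenepentanal, via Mannich base 11 (not isolated)
Conditions: aq CH2O (37%, 1.5 equiv), pyrrolidine (0.1 equiv), propanoic acid (0.1 equiv), i-PrOH, 45 °C
Reagents that add atoms: formaldehyde, C=O
Why: Amine-catalysed α-methylenation (Mannich condensation, then β-elimination of the amine): the enamine of 10 adds to the formaldehyde-derived iminium ion and Mannich base 11 loses pyrrolidine to give the 2-alkylacrolein, under weakly acidic catalytic conditions that should not aminomethylate the furan.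

**Step 5**
Reactants: 6 (3RS,5S)-9-(1,3-dioxolan-2-yl)-5-methylnon-1-en-3-ol; 12 5-(furan-3-yl)-2-methylidenepentanal
Product: 15 (6S)-7-{4-[3-(furan-3-yl)propyl]furan-2-yl}-6-methylheptanal, via hydroxyenal 13 (not isolated), via furan dioxolane 14 (not isolated)
Conditions: 12 (2.5 equiv), second-generation Hoveyda–Grubbs catalyst RuCl2(H2IMes)(=CH-C6H4-2-O-i-Pr) (5 mol%), 1,4-benzoquinone (10 mol%), CH2Cl2, 40 °C; then TsOH·H2O (0.1 equiv), acetone/H2O 10:1, 40 °C
Reagents that add atoms: water, O
Why: Olefin cross-metathesis followed by acid-induced cyclodehydration (the reaction type of step 10): the vinyl carbinol and the 2-alkylacrolein, which cannot homodimerise, are joined at the future C3=C4 bond of ring B as hydroxyenal 13, and acid then closes the ring by 5-exo-trig hemiacetal formation and loss of water (the carbinol centre becomes C2) and cleaves the dioxolane.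

**Step 6**
Reactants: 15 (6S)-7-{4-[3-(furan-3-yl)propyl]furan-2-yl}-6-methylheptanal
Product: 17 (6S)-7-{4-[3-(furan-3-yl)propyl]furan-2-yl}-6-methyl-2-methylideneheptanal, via Mannich base 16 (not isolated)
Conditions: aq CH2O (37%, 1.5 equiv), pyrrolidine (0.1 equiv), propanoic acid (0.1 equiv), i-PrOH, 45 °C
Reagents that add atoms: formaldehyde, C=O
Why: Amine-catalysed α-methylenation (Mannich condensation/elimination) as in step 4; the remote (S) centre is not α to the aldehyde and is unaffected.

**Step 7**
Reactants: 18 2,2-dimethoxyacetaldehyde; 19 ethyl 2-(triphenyl-λ5-phosphanylidene)propanoate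
Product: 20 ethyl (2E)-4,4-dimethoxy-2-methylbut-2-enoate
Conditions: 18 (60% aq solution), CH2Cl2, 25 °C
Reagents that add atoms: none
Why: Wittig olefination with a stabilised α-methyl ylide, which should give the (E)-trisubstituted enoate with the ester trans to the acetal carbon.

**Step 8**
Reactants: 20 ethyl (2E)-4,4-dimethoxy-2-methylbut-2-enoate
Product: 21 ethyl (2E)-2-methyl-4-oxobut-2-enoate
Conditions: Amberlyst 15 (acid form), acetone/H2O 20:1, 25 °C
Reagents that add atoms: water, O
Why: Acid-catalysed acetal hydrolysis under conditions mild enough to leave the ester and the (E)-alkene unchanged.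

**Step 9**
Reactants: 21 ethyl (2E)-2-methyl-4-oxobut-2-enoate
Product: 22 ethyl (2E,4RS)-4-hydroxy-2-methylhexa-2,5-dienoate
Conditions: CH2=CHMgBr (1.05 equiv), THF, −78 °C; aq NH4Cl
Reagents that add atoms: vinylmagnesium bromide, C=C[Mg]Br
Why: Grignard 1,2-addition, the aldehyde reacting far faster at −78 °C than the hindered conjugated ester; the carbinol centre is formed as a racemate and later becomes C2 of ring C.

**Step 10**
Reactants: 17 (6S)-7-{4-[3-(furan-3-yl)propyl]furan-2-yl}-6-methyl-2-methylideneheptanal; 22 ethyl (2E,4RS)-4-hydroxy-2-methylhexa-2,5-dienoate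
Product: 24 ethyl (2E)-3-{4-[(4S)-5-{4-[3-(furan-3-yl)propyl]furan-2-yl}-4-methylpentyl]furan-2-yl}-2-methylprop-2-enoate, via hydroxyenal 23 (not isolated)
Conditions: 22 (4 equiv), second-generation Hoveyda–Grubbs catalyst RuCl2(H2IMes)(=CH-C6H4-2-O-i-Pr) (8 mol% in two portions), 1,4-benzoquinone (10 mol%), CH2Cl2, 40 °C, argon sparge; then TsOH·H2O (5 mol%), 25 °C
Reagents that add atoms: none
Why: The ruthenium alkylidene first takes up the monosubstituted vinyl group of carbinol 22 and then undergoes cross-metathesis with the 1,1-disubstituted alkene of enal 17, releasing ethene and forming the trisubstituted C3=C4 bond of γ-hydroxyenal 23; acid then either isomerises the (E)-enal by reversible conjugate addition, which brings the hydroxyl and the aldehyde to the same side, or tautomerises it through the dienol to the 1,4-dicarbonyl isomer, and both pathways converge on the same furan. The closest known reaction type is the cross-metathesis of allylic alcohols with α,β-unsaturated carbonyl compounds followed by acid-induced cyclodehydration of the γ-hydroxy carbonyl product to a furan, together with the cross-metathesis of 2-substituted acroleins. Ring C closes by 5-exo-trig attack of the hydroxyl on the aldehyde carbon (O1–C5 bond) and the 2-hydroxy-2,5-dihydrofuran aromatises by loss of water, the bond made by metathesis being the ring C3=C4 bond. No stereocentre is formed: the carbinol centre of 22 becomes sp2 (C2), both alkene geometries of 23 lead to the same product, and the (S) centre is remote and untouched. The step needs cross- over homo-metathesis and chemoselectivity among the three alkenes and two furans present: enal 17 cannot homodimerise, the carbinol is used in excess and its dimer remains a competent partner, the trisubstituted enoate alkene and the furans are inert to the catalyst, and the 2,4-pattern follows from connectivity alone. The hydroxyl closes on the aldehyde and not on the ester because the ester is held away by its (E)-alkene and is the weaker electrophile.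

**Step 11**
Reactants: 24 ethyl (2E)-3-{4-[(4S)-5-{4-[3-(furan-3-yl)propyl]furan-2-yl}-4-methylpentyl]furan-2-yl}-2-methylprop-2-enoate
Product: 25 (2E)-3-{4-[(4S)-5-{4-[3-(furan-3-yl)propyl]furan-2-yl}-4-methylpentyl]furan-2-yl}-2-methylprop-2-enoic acid (CNP0088458.1)
Conditions: LiOH·H2O (3 equiv), THF/MeOH/H2O 3:1:1, 25 °C; then cold 0.5 M HCl to pH 4
Reagents that add atoms: lithium hydroxide, [Li+].[OH-]
Why: Ester saponification by acyl–oxygen cleavage; the (E)-geometry, the three furans and the non-epimerisable (S) centre should be unaffected by aqueous hydroxide, and brief cold acidification frees the acid.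

**Compound list**
1 | 2-(4-bromobutyl)-1,3-dioxolane | BrCCCCC1OCCO1 | starting material
2 | methyl (2E)-but-2-enoate | C/C=C/C(=O)OC | starting material
3 | [4-(1,3-dioxolan-2-yl)butyl]magnesium bromide | Br[Mg]CCCCC1OCCO1 | intermediate
4 | methyl (3S)-7-(1,3-dioxolan-2-yl)-3-methylheptanoate | COC(=O)C[C@@H](C)CCCCC1OCCO1 | intermediate
5 | (3S)-7-(1,3-dioxolan-2-yl)-3-methylheptanal | O=CC[C@@H](C)CCCCC1OCCO1 | intermediate
6 | (3RS,5S)-9-(1,3-dioxolan-2-yl)-5-methylnon-1-en-3-ol | C=CC(O)C[C@@H](C)CCCCC1OCCO1 | intermediate
7 | 3-bromofuran | Brc1ccoc1 | starting material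
8 | [4-(1,3-dioxolan-2-yl)butyl]zinc bromide | Br[Zn]CCCCC1OCCO1 | intermediate
9 | 2-[4-(furan-3-yl)butyl]-1,3-dioxolane | C1COC(CCCCc2ccoc2)O1 | intermediate
10 | 5-(furan-3-yl)pentanal | O=CCCCCc1ccoc1 | intermediate
11 | 5-(furan-3-yl)-2-(pyrrolidin-1-ylmethyl)pentanal (racemic) | O=CC(CN1CCCC1)CCCc1ccoc1 | intermediate
12 | 5-(furan-3-yl)-2-methylidenepentanal | C=C(C=O)CCCc1ccoc1 | intermediate
13 | (2E,4RS,6S)-10-(1,3-dioxolan-2-yl)-2-[3-(furan-3-yl)propyl]-4-hydroxy-6-methyldec-2-enal | O=C/C(CCCc1ccoc1)=C/C(O)C[C@@H](C)CCCCC1OCCO1 | intermediate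
14 | 2-[(5S)-6-{4-[3-(furan-3-yl)propyl]furan-2-yl}-5-methylhexyl]-1,3-dioxolane | C1COC(CCCC[C@H](C)Cc2cc(CCCc3ccoc3)co2)O1 | intermediate
15 | (6S)-7-{4-[3-(furan-3-yl)propyl]furan-2-yl}-6-methylheptanal | O=CCCCC[C@H](C)Cc1cc(CCCc2ccoc2)co1 | intermediate
16 | (2RS,6S)-7-{4-[3-(furan-3-yl)propyl]furan-2-yl}-6-methyl-2-(pyrrolidin-1-ylmethyl)heptanal | O=CC(CN1CCCC1)CCC[C@H](C)Cc1cc(CCCc2ccoc2)co1 | intermediate
17 | (6S)-7-{4-[3-(furan-3-yl)propyl]furan-2-yl}-6-methyl-2-methylideneheptanal | C=C(C=O)CCC[C@H](C)Cc1cc(CCCc2ccoc2)co1 | intermediate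
18 | 2,2-dimethoxyacetaldehyde | COC(OC)C=O | starting material
19 | ethyl 2-(triphenyl-λ5-phosphanylidene)propanoate | CCOC(=O)C(C)=P(c1ccccc1)(c1ccccc1)c1ccccc1 | starting material
20 | ethyl (2E)-4,4-dimethoxy-2-methylbut-2-enoate | CCOC(=O)/C(C)=C/C(OC)OC | intermediate
21 | ethyl (2E)-2-methyl-4-oxobut-2-enoate | CCOC(=O)/C(C)=C/C=O | intermediate
22 | ethyl (2E,4RS)-4-hydroxy-2-methylhexa-2,5-dienoate | CCOC(=O)/C(C)=C/C(O)C=C | intermediate
23 | ethyl (2E,4RS,5E,10S)-6-formyl-11-{4-[3-(furan-3-yl)propyl]furan-2-yl}-4-hydroxy-2,10-dimethylundeca-2,5-dienoate | CCOC(=O)/C(C)=C/C(O)/C=C(/C=O)CCC[C@H](C)Cc1cc(CCCc2ccoc2)co1 | intermediate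
24 | ethyl (2E)-3-{4-[(4S)-5-{4-[3-(furan-3-yl)propyl]furan-2-yl}-4-methylpentyl]furan-2-yl}-2-methylprop-2-enoate | CCOC(=O)/C(C)=C/c1cc(CCC[C@H](C)Cc2cc(CCCc3ccoc3)co2)co1 | intermediate
25 | (2E)-3-{4-[(4S)-5-{4-[3-(furan-3-yl)propyl]furan-2-yl}-4-methylpentyl]furan-2-yl}-2-methylprop-2-enoic acid (CNP0088458.1) | C/C(=C\c1cc(CCC[C@H](C)Cc2cc(CCCc3ccoc3)co2)co1)C(=O)O | target

**Step count**
Total: 11 steps. Longest linear sequence: 6 steps (1 → 4 → 6 → 15 → 17 → 24 → 25; the branch from 7 through 10 and 12 is equally long).

**Steps most likely to fail**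

Step 10 (key step). The cross-metathesis between two hindered alkenes may be slow, and self-metathesis or ruthenium hydride isomerisation of the doubly allylic carbinol to a ketone may overtake it. The fallback replaces the intermolecular metathesis by a ring-closing one through a temporary acetal tether. It sets out from 17: trimethyl orthoformate and pyridinium p-toluenesulfonate in methanol would give dimethyl acetal F1. Acid-catalysed exchange with carbinol 22 in toluene, with removal of methanol, would give mixed acetal F2. Ring-closing metathesis with the second-generation Grubbs catalyst would then form the C3=C4 bond inside the ring to give 2-methoxy-2,5-dihydrofuran F3. Acid-induced loss of methanol would aromatise F3, and the fallback comes back at 24.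

Step 5. The same cross-metathesis may stall at low conversion with this pair, or the furan aldehyde may oligomerise under the acid needed for cyclodehydration and acetal cleavage. The fallback is a classical Paal–Knorr closure. It sets out from 4 and 10: chloromethyllithium (ICH2Cl, MeLi, −78 °C) would convert ester 4 into chloromethyl ketone F4. Aldehyde 10 and pyrrolidine would give enamine F5, which would be alkylated with F4 (NaI, MeCN) and hydrolysed to γ-keto aldehyde F6. Dilute aqueous acid would then cyclodehydrate F6 and cleave the dioxolane, coming back at 15.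

Step 1. Facial selectivity may be insufficient with the acetal-bearing Grignard reagent, and 1,2-addition may compete. The fallback replaces catalyst control by auxiliary control. It sets out from 1, which would be converted into Grignard reagent 3 as in step 1. Separately, (4S)-4-phenyl-1,3-oxazolidin-2-one would be N-acylated with (E)-but-2-enoyl chloride to N-crotonyl oxazolidinone F7. Grignard reagent 3 with CuBr·SMe2 would add to the chelated s-cis enoyl unit of F7 on the face opposite the phenyl group to give adduct F8, which could be purified as a single diastereomer. Sodium methoxide in methanol would release the auxiliary and come back at 4.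

**Further compounds**
F1 | step 10 | 2-[(2S)-7,7-dimethoxy-2-methyl-6-methylideneheptyl]-4-[3-(furan-3-yl)propyl]furan | C=C(C(OC)OC)CCC[C@H](C)Cc1cc(CCCc2ccoc2)co1
F2 | step 10 | ethyl (2E)-4-{[(6S)-7-{4-[3-(furan-3-yl)propyl]furan-2-yl}-1-methoxy-6-methyl-2-methylideneheptyl]oxy}-2-methylhexa-2,5-dienoate (mixture of diastereomers) | CCOC(=O)/C(C)=C/C(C=C)OC(OC)C(=C)CCC[C@H](C)Cc1cc(CCCc2ccoc2)co1
F3 | step 10 | ethyl (2E)-3-{4-[(4S)-5-{4-[3-(furan-3-yl)propyl]furan-2-yl}-4-methylpentyl]-5-methoxy-2,5-dihydrofuran-2-yl}-2-methylprop-2-enoate (mixture of diastereomers) | CCOC(=O)/C(C)=C/C1OC(OC)C(CCC[C@H](C)Cc2cc(CCCc3ccoc3)co2)=C1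
F4 | step 5 | (4S)-1-chloro-8-(1,3-dioxolan-2-yl)-4-methyloctan-2-one | ClCC(=O)C[C@@H](C)CCCCC1OCCO1
F5 | step 5 | 1-[(1E)-5-(furan-3-yl)pent-1-en-1-yl]pyrrolidine | C1CCN(C1)/C=C/CCCc1ccoc1
F6 | step 5 | (2RS,6S)-10-(1,3-dioxolan-2-yl)-2-[3-(furan-3-yl)propyl]-6-methyl-4-oxodecanal | O=CC(CCCc1ccoc1)CC(=O)C[C@@H](C)CCCCC1OCCO1
F7 | step 1 | (4S)-3-[(2E)-but-2-enoyl]-4-phenyl-1,3-oxazolidin-2-one | C/C=C/C(=O)N1[C@@H](c2ccccc2)COC1=O
F8 | step 1 | (4S)-3-[(3S)-7-(1,3-dioxolan-2-yl)-3-methylheptanoyl]-4-phenyl-1,3-oxazolidin-2-one | O=C(C[C@@H](C)CCCCC1OCCO1)N1[C@@H](c2ccccc2)COC1=O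
A1 | direct plan | (4S)-7-bromo-4-methylhept-1-yne | BrCCC[C@H](C)CC#C
A2 | direct plan | ethyl 4-(furan-3-yl)butanoate | CCOC(=O)CCCc1ccoc1
A3 | direct plan | (8S)-11-bromo-1-(furan-3-yl)-8-methylundec-5-yn-4-one | BrCCC[C@H](C)CC#CC(=O)CCCc1ccoc1
A4 | direct plan | 2-[(2S)-5-bromo-2-methylpentyl]-4-[3-(furan-3-yl)propyl]furan | BrCCC[C@H](C)Cc1cc(CCCc2ccoc2)co1
A5 | direct plan | 4-bromofuran-2-carbaldehyde | O=Cc1cc(Br)co1
A6 | direct plan | 4-[(4S)-5-{4-[3-(furan-3-yl)propyl]furan-2-yl}-4-methylpentyl]furan-2-carbaldehyde | O=Cc1cc(CCC[C@H](C)Cc2cc(CCCc3ccoc3)co2)co1
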